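**Plan**

- Retrosynthetic cuts: the acetate, then the aryl ether C–O bond to umbelliferone, then the ring bond between the CH that carries the oxymethyl arm and the methylidene-bearing sp2 ring carbon, then the enol ether C=C, and last the bond between the carbinol carbon and the quaternary carbon.
- Enabling feature: in the cyclohexane the CH bearing the CH2O arm is bonded directly to the ring carbon that carries the exocyclic CH2, so this ring bond and the C=CH2 unit can both arise when an enol ether carbon attacks the internal carbon of a terminal alkyne.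
- Forward order: pent-4-ynal is reverse-prenylated, the vinyl group is cut to an aldehyde and re-extended to a methyl enol ether, the single ring is closed by gold catalysis with methanol capture, and the coumarin is attached afterwards.
- Stereochemistry: the oxygen-bearing carbon is set by reagent control (isopinocampheyl groups from (+)-α-pinene) in the allylboration; the second ring stereocentre is set cis to it in a chair-like cyclisation.

Key step: step 6

Remark: (−)-Ipc2BH denotes crystalline diisopinocampheylborane prepared from (+)-α-pinene and BH3·SMe2 by the standard procedure and is treated as a stock reagent. Pent-4-ynal is made fresh because it is volatile.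

**Step 1**
Reactants: 1 pent-4-yn-1-ol
Product: 2 pent-4-ynal
Conditions: Dess–Martin periodinane, CH2Cl2, 0 °C → rt; short-path distillation
Reagents that add atoms: none
Why: Dess–Martin oxidation of a primary alcohol should stop cleanly at the aldehyde and leave the terminal alkyne untouched.

**Step 2**
Reactants: 2 pent-4-ynal; 3 3-methylbuta-1,2-diene
Product: 6 (4R)-3,3-dimethyloct-1-en-7-yn-4-ol, via allylborane 4 (not isolated), via borinate ester 5 (not isolated)
Conditions: (−)-Ipc2BH, THF, −25 °C; then 2, −78 °C → rt; NaOH, H2O2, 0 °C
Reagents that add atoms: none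
Why: In this Brown asymmetric reverse prenylation, hydroboration of the allene puts boron on the CH2 terminus, the resulting γ,γ-dimethylallylborane (which has no B–H left to attack the alkyne) adds through a closed chair transition state with allylic transposition to build the quaternary carbon, and the isopinocampheyl groups derived from (+)-α-pinene should direct the transfer to the Si face of the aldehyde, which sets the (R)-carbinol.

**Step 3**
Reactants: 6 (4R)-3,3-dimethyloct-1-en-7-yn-4-ol
Product: 7 tert-butyl{[(4R)-3,3-dimethyloct-1-en-7-yn-4-yl]oxy}dimethylsilane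
Conditions: TBSOTf, 2,6-lutidine, CH2Cl2, 0 °C
Reagents that add atoms: tert-butyldimethylsilyl trifluoromethanesulfonate, CC(C)(C)[Si](C)(C)OS(=O)(=O)C(F)(F)F
Why: Silylation with the silyl triflate and a hindered pyridine base is the standard way to protect a secondary alcohol next to a quaternary carbon and does not touch the stereocentre.

**Step 4**
Reactants: 7 tert-butyl{[(4R)-3,3-dimethyloct-1-en-7-yn-4-yl]oxy}dimethylsilane
Product: 9 (3R)-3-[(tert-butyldimethylsilyl)oxy]-2,2-dimethylhept-6-ynal, via ozonide 8 (not isolated)
Conditions: O3, CH2Cl2, −78 °C (Sudan III endpoint); then PPh3, −78 °C → rt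
Reagents that add atoms: ozone, [O-][O+]=O
Why: Ozonolysis of the monosubstituted alkene is far faster than attack on the terminal alkyne when the ozone feed is stopped at the indicator endpoint, and the resulting aldehyde has no α-hydrogen, so the β-silyloxy centre cannot be lost by enolisation or elimination.

**Step 5**
Reactants: 9 (3R)-3-[(tert-butyldimethylsilyl)oxy]-2,2-dimethylhept-6-ynal; 10 (methoxymethyl)triphenylphosphonium chloride
Product: 12 tert-butyl{[(4R)-1-methoxy-3,3-dimethyloct-1-en-7-yn-4-yl]oxy}dimethylsilane (E/Z mixture), via phosphorus ylide 11 (not isolated)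
Conditions: KOtBu (slightly less than 10), THF, 0 °C; then 9, 0 °C → rt
Reagents that add atoms: none
Why: Wittig methoxymethylenation of a non-enolisable aldehyde should give the methyl enol ether as an E/Z mixture that needs no separation, and keeping the salt in slight excess over the base leaves the terminal alkyne protonated.

**Step 6**
Reactants: 12 tert-butyl{[(4R)-1-methoxy-3,3-dimethyloct-1-en-7-yn-4-yl]oxy}dimethylsilane (E/Z mixture); 13 methanol
Product: 14 tert-butyl{[(1R,3S)-3-(dimethoxymethyl)-2,2-dimethyl-4-methylidenecyclohexyl]oxy}dimethylsilane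
Conditions: [JohnPhosAu(NCMe)]SbF6 (3 mol%), MeOH (10 equiv), 4 Å MS, CH2Cl2, 0 °C → rt
Reagents that add atoms: none
Why: The cationic phosphine–gold(I) centre binds the terminal alkyne and the enol ether β-carbon attacks the internal alkyne carbon anti to gold, which closes the cyclohexane and leaves a vinylgold oxocarbenium ion; methanol 13 adds to the oxocarbenium carbon and the proton so released cleaves the C–Au bond, giving the exocyclic methylidene and the dimethyl acetal and returning the catalyst. The closest known reactions are the gold(I)-catalysed alkoxycyclisation of 1,7-enynes and the Conia-ene-type carbocyclisation of enol ethers onto alkynes. The one ring closes in the 6-exo-dig mode, which for a terminal alkyne is the Markovnikov mode and is preferred to 7-endo attack. The new ring stereocentre is controlled by the existing silyloxy-bearing carbon through a chair-like transition state in which the silyloxy group and the developing oxocarbenium arm are both equatorial, so the two substituents should end up cis (1,3-diequatorial). The step needs ring closure to outrun plain methanol addition to the enol ether or the alkyne; the gem-dimethyl quaternary carbon compresses the chain towards closure and blocks enol ether migration, while a limited methanol charge over molecular sieves keeps acid-catalysed acetalisation slow. Both enol ether geometries converge on one product because the acetal carbon is not stereogenic.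

**Step 7**
Reactants: 14 tert-butyl{[(1R,3S)-3-(dimethoxymethyl)-2,2-dimethyl-4-methylidenecyclohexyl]oxy}dimethylsilane
Product: 15 (1S,3R)-3-[(tert-butyldimethylsilyl)oxy]-2,2-dimethyl-6-methylidenecyclohexane-1-carbaldehyde
Conditions: PPTS (cat.), acetone/H2O, rt; crude product used at once
Reagents that add atoms: water, O
Why: Pyridinium-buffered acetal hydrolysis is mild enough to spare the hindered secondary TBS ether and should not enolise the β,γ-unsaturated aldehyde, so neither the α-stereocentre nor the position of the exocyclic alkene is disturbed.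

**Step 8**
Reactants: 15 (1S,3R)-3-[(tert-butyldimethylsilyl)oxy]-2,2-dimethyl-6-methylidenecyclohexane-1-carbaldehyde
Product: 16 {(1S,3R)-3-[(tert-butyldimethylsilyl)oxy]-2,2-dimethyl-6-methylidenecyclohexyl}methanol
Conditions: NaBH4, MeOH, 0 °C
Reagents that add atoms: none
Why: Borohydride reduction of the aldehyde at 0 °C is fast and removes the carbonyl group that made the adjacent stereocentre epimerisable.

**Step 9**
Reactants: 16 {(1S,3R)-3-[(tert-butyldimethylsilyl)oxy]-2,2-dimethyl-6-methylidenecyclohexyl}methanol; 17 umbelliferone (7-hydroxy-2H-chromen-2-one)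
Product: 18 7-({(1S,3R)-3-[(tert-butyldimethylsilyl)oxy]-2,2-dimethyl-6-methylidenecyclohexyl}methoxy)-2H-chromen-2-one
Conditions: PPh3, DIAD, THF, 0 °C → rt (50 °C if slow)
Reagents that add atoms: none
Why: In this Mitsunobu etherification the acidic 7-hydroxycoumarin protonates the betaine readily and its phenoxide displaces the oxyphosphonium at the primary carbon, so no stereocentre is involved.

**Step 10**
Reactants: 18 7-({(1S,3R)-3-[(tert-butyldimethylsilyl)oxy]-2,2-dimethyl-6-methylidenecyclohexyl}methoxy)-2H-chromen-2-one
Product: 19 7-{[(1S,3R)-3-hydroxy-2,2-dimethyl-6-methylidenecyclohexyl]methoxy}-2H-chromen-2-one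
Conditions: HF·pyridine, THF/pyridine, 0 °C → rt
Reagents that add atoms: none
Why: Fluoride cleavage of the Si–O bond with buffered HF·pyridine is non-basic, so the coumarin lactone stays closed and the exocyclic alkene does not migrate.

**Step 11**
Reactants: 19 7-{[(1S,3R)-3-hydroxy-2,2-dimethyl-6-methylidenecyclohexyl]methoxy}-2H-chromen-2-one
Product: 20 (1R,3S)-2,2-dimethyl-4-methylidene-3-{[(2-oxo-2H-chromen-7-yl)oxy]methyl}cyclohexyl acetate (CNP0300702.1)
Conditions: Ac2O, pyridine, DMAP (cat.), CH2Cl2, rt
Reagents that add atoms: acetic anhydride, CC(=O)OC(C)=O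
Why: DMAP-catalysed acylation esterifies the hindered equatorial secondary alcohol at oxygen with retention of configuration.

**Compound list**

1 | pent-4-yn-1-ol | C#CCCCO | starting material
2 | pent-4-ynal | C#CCCC=O | intermediate
3 | 3-methylbuta-1,2-diene | CC(C)=C=C | starting material
4 | (3-methylbut-2-en-1-yl)bis[(1R,2S,3R,5R)-2,6,6-trimethylbicyclo[3.1.1]heptan-3-yl]borane | CC(C)=CCB([C@@H]1C[C@@H]2C[C@@H](C2(C)C)[C@H]1C)[C@@H]1C[C@@H]2C[C@@H](C2(C)C)[C@H]1C | intermediate
5 | (4R)-3,3-dimethyloct-1-en-7-yn-4-yl bis[(1R,2S,3R,5R)-2,6,6-trimethylbicyclo[3.1.1]heptan-3-yl]borinate | C=CC(C)(C)[C@H](OB([C@@H]1C[C@@H]2C[C@@H](C2(C)C)[C@H]1C)[C@@H]1C[C@@H]2C[C@@H](C2(C)C)[C@H]1C)CCC#C | intermediate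
6 | (4R)-3,3-dimethyloct-1-en-7-yn-4-ol | C=CC(C)(C)[C@H](O)CCC#C | intermediate
7 | tert-butyl{[(4R)-3,3-dimethyloct-1-en-7-yn-4-yl]oxy}dimethylsilane | C=CC(C)(C)[C@H](O[Si](C)(C)C(C)(C)C)CCC#C | intermediate
8 | tert-butyl{[(3R)-2-methyl-2-(1,2,4-trioxolan-3-yl)hept-6-yn-3-yl]oxy}dimethylsilane (ozonide, mixture at the trioxolane carbon) | C1OC(OO1)C(C)(C)[C@H](O[Si](C)(C)C(C)(C)C)CCC#C | intermediate
9 | (3R)-3-[(tert-butyldimethylsilyl)oxy]-2,2-dimethylhept-6-ynal | O=CC(C)(C)[C@H](O[Si](C)(C)C(C)(C)C)CCC#C | intermediate
10 | (methoxymethyl)triphenylphosphonium chloride | [Cl-].COC[P+](c1ccccc1)(c1ccccc1)c1ccccc1 | starting material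
11 | (methoxymethylidene)triphenyl-λ5-phosphane | COC=P(c1ccccc1)(c1ccccc1)c1ccccc1 | intermediate
12 | tert-butyl{[(4R)-1-methoxy-3,3-dimethyloct-1-en-7-yn-4-yl]oxy}dimethylsilane (E/Z mixture) | COC=CC(C)(C)[C@H](O[Si](C)(C)C(C)(C)C)CCC#C | intermediate
13 | methanol | CO | starting material
14 | tert-butyl{[(1R,3S)-3-(dimethoxymethyl)-2,2-dimethyl-4-methylidenecyclohexyl]oxy}dimethylsilane | C=C1CC[C@@H](O[Si](C)(C)C(C)(C)C)C(C)(C)[C@H]1C(OC)OC | intermediate
15 | (1S,3R)-3-[(tert-butyldimethylsilyl)oxy]-2,2-dimethyl-6-methylidenecyclohexane-1-carbaldehyde | C=C1CC[C@@H](O[Si](C)(C)C(C)(C)C)C(C)(C)[C@H]1C=O | intermediate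
16 | {(1S,3R)-3-[(tert-butyldimethylsilyl)oxy]-2,2-dimethyl-6-methylidenecyclohexyl}methanol | C=C1CC[C@@H](O[Si](C)(C)C(C)(C)C)C(C)(C)[C@H]1CO | intermediate
17 | umbelliferone (7-hydroxy-2H-chromen-2-one) | O=c1ccc2ccc(O)cc2o1 | starting material
18 | 7-({(1S,3R)-3-[(tert-butyldimethylsilyl)oxy]-2,2-dimethyl-6-methylidenecyclohexyl}methoxy)-2H-chromen-2-one | C=C1CC[C@@H](O[Si](C)(C)C(C)(C)C)C(C)(C)[C@H]1COc1ccc2ccc(=O)oc2c1 | intermediate
19 | 7-{[(1S,3R)-3-hydroxy-2,2-dimethyl-6-methylidenecyclohexyl]methoxy}-2H-chromen-2-one | C=C1CC[C@@H](O)C(C)(C)[C@H]1COc1ccc2ccc(=O)oc2c1 | intermediate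
20 | (1R,3S)-2,2-dimethyl-4-methylidene-3-{[(2-oxo-2H-chromen-7-yl)oxy]methyl}cyclohexyl acetate | C=C1CC[C@@H](OC(C)=O)C(C)(C)[C@H]1COc1ccc2ccc(=O)oc2c1 | target

**Step count and risks**

Total step count: 11. Longest linear sequence: 11 steps, from pent-4-yn-1-ol 1 to 20.

Steps most likely to fail:

Step 6. Methanol may add to the enol ether (acid-catalysed formation of an acyclic acetal) or to the gold-bound alkyne faster than the ring closes, or the two faces of the enol ether carbon may be poorly discriminated so that cis and trans ring isomers form together. The fallback sets out from 12 and changes the nucleophile to a silyl enol ether, which methanol cannot divert into an acetal. Brief treatment of 12 with dilute aqueous HCl in THF should hydrolyse the enol ether to (4R)-4-[(tert-butyldimethylsilyl)oxy]-3,3-dimethyloct-7-ynal F1. TIPSOTf and Et3N in CH2Cl2 should convert this into tert-butyl{[(4R)-3,3-dimethyl-1-{[tri(propan-2-yl)silyl]oxy}oct-1-en-7-yn-4-yl]oxy}dimethylsilane F2. Under the established gold(I) conditions for silyl enol ether carbocyclisation (Ph3PAuCl/AgBF4, CH2Cl2/MeOH) F2 should close in the same 6-exo-dig sense and deliver aldehyde 15 directly; the route is rejoined at 15 and step 7 is skipped.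

Step 9. Displacement of the oxyphosphonium at the β-branched CH2, flanked by the quaternary carbon and the methylidene carbon, may be so slow that the betaine is consumed by hydrazide alkylation or elimination. The fallback sets out from 16 and reverses the polarity of the ether formation: palladium-catalysed C–O cross-coupling of the primary alcohol with commercial 7-bromocoumarin (tBuBrettPhos Pd G3, Cs2CO3, toluene, 80 °C) forms the aryl–oxygen bond instead and should give 18, where the route is rejoined. It makes no compound outside the list (F0).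

Step 2. Enantiofacial control in the allyl transfer may be incomplete, and any Ipc2BH left over could hydroborate the alkyne or reduce the aldehyde. The fallback sets out from 2 and moves the stereo-determining event to a catalytic ketone reduction. Zinc-mediated Barbier addition of prenyl bromide (Zn, THF/aq. NH4Cl), which reacts at its γ-carbon, should give racemic 3,3-dimethyloct-1-en-7-yn-4-ol F3. Dess–Martin oxidation should give 3,3-dimethyloct-1-en-7-yn-4-one F4. Corey–Bakshi–Shibata reduction ((S)-Me-CBS, catecholborane, toluene, −78 °C), which distinguishes the tert-alkyl from the primary alkyl side of the ketone, should return the (R)-alcohol 6, where the route is rejoined.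

**Further compounds**

F1 | step 6 | (4R)-4-[(tert-butyldimethylsilyl)oxy]-3,3-dimethyloct-7-ynal | O=CCC(C)(C)[C@H](O[Si](C)(C)C(C)(C)C)CCC#C
F2 | step 6 | tert-butyl{[(4R)-3,3-dimethyl-1-{[tri(propan-2-yl)silyl]oxy}oct-1-en-7-yn-4-yl]oxy}dimethylsilane | CC(C)[Si](OC=CC(C)(C)[C@H](O[Si](C)(C)C(C)(C)C)CCC#C)(C(C)C)C(C)C
F0 | step 9 | none | none
F3 | step 2 | rac-3,3-dimethyloct-1-en-7-yn-4-ol | C=CC(C)(C)C(O)CCC#C
F4 | step 2 | 3,3-dimethyloct-1-en-7-yn-4-one | C=CC(C)(C)C(=O)CCC#C
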